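**Retrosynthetic overview**

- The target is the (3R,4R)-butyrolactone carrying a vanillyl group on C3 and an (S)-aryl carbinol on C4. The last steps only unmask three oxygens (carbinol O–Si, two aryl O–benzyl).
- The butyrolactone is the only ring the route forms, and it is closed after the key step: the ring C5H2–O is made by reducing an imide carbonyl, and the new primary alcohol closes onto the C2 methyl ester.
- Key disconnection: the bond from ring C4 to the exocyclic carbinol carbon. The carbinol oxygen and the ring C5–O are 1,3-related through C4, so with C5 raised to the acyl level (N-acyloxazolidinone) C4 is an enolisable CH2 and this bond is a syn-aldol bond to O-benzylvanillin. The aldol sets C4 and the carbinol together.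
- With C5 at the acyl level the ring atoms C2–C3–C4–C5 are an (R)-2-benzylsuccinate. It comes from a Stobbe condensation of the same aldehyde with dimethyl succinate, followed by asymmetric hydrogenation (sets C3).

Key step: step 4

Remark on numbering: positions are named by the lactone ring (C2 carbonyl, C3 benzyl-bearing, C4 carbinol-bearing, C5 OCH2); "carbinol" is the exocyclic CH(OH)Ar carbon.

Remark on step 2: the (S,S) hand of Et-DuPHOS is assigned by analogy with itaconate half-esters. If the catalyst named should deliver the S acid, its commercial antipode is used and nothing else changes.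

**Route**

Step 1
Reactants: 1 4-(benzyloxy)-3-methoxybenzaldehyde; 2 dimethyl succinate
Product: 4 (E)-4-[4-(benzyloxy)-3-methoxyphenyl]-3-(methoxycarbonyl)but-3-enoic acid, via Stobbe lactone 3 (not isolated)
Conditions: NaOMe (1.5 equiv), MeOH, reflux; then aq. HCl
Reagents that add atoms: none
Why: Stobbe condensation: the succinate enolate adds to the aldehyde, the aldolate lactonises to 3, and E1cB opening gives the half-ester with the free acid on the CH2 arm; the E alkene (aryl trans to CO2Me) is the conjugated, less strained isomer, and no stereocenter is formed.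

Step 2
Reactants: 4 (E)-half-ester acid
Product: 5 (3R)-4-[4-(benzyloxy)-3-methoxyphenyl]-3-(methoxycarbonyl)butanoic acid
Conditions: H2 (5 bar), [Rh(cod)((S,S)-Et-DuPHOS)]BF4 (0.5 mol %), NaOMe (10 mol %), MeOH, rt
Reagents that add atoms: none
Why: Asymmetric hydrogenation of a Stobbe itaconate half-ester: the carboxylate arm and the alkene chelate monovalent rhodium and the C2-symmetric bisphospholane selects the alkene face, setting the future ring C3 as R; aryl benzyl ethers are inert to this homogeneous catalyst.

Step 3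
Reactants: 5 (3R)-half-ester acid; 6 (S)-4-benzyl-2-oxazolidinone
Product: 8 methyl (2R)-2-[4-(benzyloxy)-3-methoxybenzyl]-4-[(4S)-4-benzyl-2-oxo-1,3-oxazolidin-3-yl]-4-oxobutanoate, via mixed pivalic anhydride 7 (not isolated)
Conditions: PivCl, Et3N, THF, −20 °C; then 6, LiCl, −20 °C → rt
Reagents that add atoms: none
Why: Mixed-anhydride N-acylation of an oxazolidinone (LiCl/Et3N variant): the oxazolidinone attacks the unhindered carbonyl of 7 rather than the pivaloyl carbonyl, and Et3N does not enolise the ester-bearing stereocenter.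

Step 4
Reactants: 8 succinate imide; 1 4-(benzyloxy)-3-methoxybenzaldehyde
Product: 10 methyl (2R,3S)-2-[4-(benzyloxy)-3-methoxybenzyl]-4-[(4S)-4-benzyl-2-oxo-1,3-oxazolidin-3-yl]-3-{(S)-[4-(benzyloxy)-3-methoxyphenyl](hydroxy)methyl}-4-oxobutanoate, via Z boron enolate 9 (not isolated)
Conditions: Bu2BOTf (1.1 equiv), i-Pr2NEt (1.3 equiv), CH2Cl2, 0 °C; then 1, −78 → 0 °C; pH 7 buffer, MeOH, 30% H2O2, 0 °C
Reagents that add atoms: none
Why: Bu2BOTf and i-Pr2NEt enolise only the imide CH2 (the boron-complexed imide is far more acidic than the α-branched ester CH) to the Z(O)-boron enolate 9, which adds to the aldehyde through a closed Zimmerman–Traxler chair in which the oxazolidinone carbonyl points away from the enolate oxygen. The closest known reaction type is the Evans syn-aldol of succinate-derived N-acyloxazolidinones with aldehydes; no ring is closed. The new ring-C4 stereocenter is controlled by the auxiliary, whose 4-benzyl group blocks one enolate face, and the carbinol stereocenter is controlled by the Z enolate geometry in the chair, which enforces the syn relationship that maps onto (4R) and the S carbinol of the target. The step needs reagent control over the resident stereocenter next to the enolate carbon, which the tight boron chair should secure because the two arms of that center (CO2Me and CH2Ar) are of similar size and bias the enolate faces only weakly. It also needs the aldolate not to lactonise onto the methyl ester; that closure would give a lactone with cis substituents on adjacent carbons and is held back by the boron chelate, so cold buffered oxidative work-up should return the open hydroxy ester. In one operation the second aryl ring is attached, the carbon skeleton is completed and two of the three stereocenters are set.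

Step 5
Reactants: 10 syn-aldol adduct
Product: 11 methyl (2R,3S)-2-[4-(benzyloxy)-3-methoxybenzyl]-4-[(4S)-4-benzyl-2-oxo-1,3-oxazolidin-3-yl]-3-{(S)-[4-(benzyloxy)-3-methoxyphenyl][(tert-butyldimethylsilyl)oxy]methyl}-4-oxobutanoate
Conditions: TBSOTf, 2,6-lutidine, CH2Cl2, −78 → 0 °C
Reagents that add atoms: tert-butyldimethylsilyl triflate, CC(C)(C)[Si](C)(C)OS(=O)(=O)C(F)(F)F
Why: Silyl triflate silylation of a hindered secondary alcohol; it blocks the carbinol oxygen so that only the primary alcohol made in step 6 can lactonise, and it shuts off retro-aldol cleavage; no stereocenter is touched.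

Step 6
Reactants: 11 silylated aldol imide
Product: 13 (3R,4R)-3-[4-(benzyloxy)-3-methoxybenzyl]-4-{(S)-[4-(benzyloxy)-3-methoxyphenyl][(tert-butyldimethylsilyl)oxy]methyl}dihydrofuran-2(3H)-one, via hydroxy ester 12 (not isolated)
Conditions: NaBH4 (3 equiv), THF/H2O 4:1, 0 °C → rt; then DBU (0.1 equiv), toluene, 40 °C
Reagents that add atoms: none
Why: Borohydride reduction of an N-acyloxazolidinone in aqueous THF: hydride adds to the exocyclic imide carbonyl, the hemiaminal collapses to the aldehyde and this is reduced to primary alcohol 12 while the methyl ester is inert to NaBH4; 12 then closes the lactone by 5-exo-trig acyl substitution at the ester, giving the trans-3,4-disubstituted ring with no stereocenter touched.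

Step 7
Reactants: 13 silylated lactone
Product: 14 (3R,4R)-3-[4-(benzyloxy)-3-methoxybenzyl]-4-{(S)-[4-(benzyloxy)-3-methoxyphenyl](hydroxy)methyl}dihydrofuran-2(3H)-one
Conditions: TBAF (1.5 equiv), AcOH (1.5 equiv), THF, 0 °C → rt
Reagents that add atoms: none
Why: Fluoride desilylation buffered with AcOH, so the freed alkoxide is protonated at once and does not translactonise; the lactone through the primary oxygen is in any case the more stable five-membered lactone, because the alternative through the carbinol oxygen would carry cis substituents.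

Step 8
Reactants: 14 dibenzyl ether of the target
Product: 15 (3R,4R)-4-[(S)-hydroxy(4-hydroxy-3-methoxyphenyl)methyl]-3-(4-hydroxy-3-methoxybenzyl)dihydrofuran-2(3H)-one
Conditions: H2 (1 atm), 10% Pd/C, EtOAc, rt, stopped when 14 is consumed
Reagents that add atoms: none
Why: Hydrogenolysis of aryl benzyl ethers on Pd/C in a neutral, acid-free solvent is much faster than hydrogenolysis of a secondary benzylic alcohol, as relied on routinely for p-hydroxyphenyl carbinols in lignin model chemistry; no stereocenter is touched.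

**Compound list**

1 | 4-(benzyloxy)-3-methoxybenzaldehyde (O-benzylvanillin) | COc1cc(C=O)ccc1OCc1ccccc1 | starting material
2 | dimethyl succinate | COC(=O)CCC(=O)OC | starting material
3 | methyl 2-[4-(benzyloxy)-3-methoxyphenyl]-5-oxotetrahydrofuran-3-carboxylate (Stobbe lactone, mixture of isomers) | COC(=O)C1CC(=O)OC1c1ccc(OCc2ccccc2)c(OC)c1 | intermediate
4 | (E)-4-[4-(benzyloxy)-3-methoxyphenyl]-3-(methoxycarbonyl)but-3-enoic acid | COC(=O)/C(CC(=O)O)=C/c1ccc(OCc2ccccc2)c(OC)c1 | intermediate
5 | (3R)-4-[4-(benzyloxy)-3-methoxyphenyl]-3-(methoxycarbonyl)butanoic acid | COC(=O)[C@@H](CC(=O)O)Cc1ccc(OCc2ccccc2)c(OC)c1 | intermediate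
6 | (S)-4-benzyl-2-oxazolidinone | O=C1OC[C@H](Cc2ccccc2)N1 | starting material
7 | mixed anhydride of 5 with pivalic acid | COC(=O)[C@@H](CC(=O)OC(=O)C(C)(C)C)Cc1ccc(OCc2ccccc2)c(OC)c1 | intermediate
8 | methyl (2R)-2-[4-(benzyloxy)-3-methoxybenzyl]-4-[(4S)-4-benzyl-2-oxo-1,3-oxazolidin-3-yl]-4-oxobutanoate | COC(=O)[C@@H](CC(=O)N1[C@@H](Cc2ccccc2)COC1=O)Cc1ccc(OCc2ccccc2)c(OC)c1 | intermediate
9 | Z(O)-dibutylboron enolate of 8 | COC(=O)[C@H](Cc1ccc(OCc2ccccc2)c(OC)c1)/C=C(\OB(CCCC)CCCC)N1[C@@H](Cc2ccccc2)COC1=O | intermediate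
10 | methyl (2R,3S)-2-[4-(benzyloxy)-3-methoxybenzyl]-4-[(4S)-4-benzyl-2-oxo-1,3-oxazolidin-3-yl]-3-{(S)-[4-(benzyloxy)-3-methoxyphenyl](hydroxy)methyl}-4-oxobutanoate | COC(=O)[C@H](Cc1ccc(OCc2ccccc2)c(OC)c1)[C@H](C(=O)N1[C@@H](Cc2ccccc2)COC1=O)[C@H](O)c1ccc(OCc2ccccc2)c(OC)c1 | intermediate
11 | tert-butyldimethylsilyl ether of 10 at the carbinol oxygen | COC(=O)[C@H](Cc1ccc(OCc2ccccc2)c(OC)c1)[C@H](C(=O)N1[C@@H](Cc2ccccc2)COC1=O)[C@H](O[Si](C)(C)C(C)(C)C)c1ccc(OCc2ccccc2)c(OC)c1 | intermediate
12 | methyl (2R,3R)-2-[4-(benzyloxy)-3-methoxybenzyl]-3-{(S)-[4-(benzyloxy)-3-methoxyphenyl][(tert-butyldimethylsilyl)oxy]methyl}-4-hydroxybutanoate | COC(=O)[C@H](Cc1ccc(OCc2ccccc2)c(OC)c1)[C@H](CO)[C@H](O[Si](C)(C)C(C)(C)C)c1ccc(OCc2ccccc2)c(OC)c1 | intermediate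
13 | (3R,4R)-3-[4-(benzyloxy)-3-methoxybenzyl]-4-{(S)-[4-(benzyloxy)-3-methoxyphenyl][(tert-butyldimethylsilyl)oxy]methyl}dihydrofuran-2(3H)-one | COc1cc(C[C@H]2C(=O)OC[C@@H]2[C@H](O[Si](C)(C)C(C)(C)C)c2ccc(OCc3ccccc3)c(OC)c2)ccc1OCc1ccccc1 | intermediate
14 | (3R,4R)-3-[4-(benzyloxy)-3-methoxybenzyl]-4-{(S)-[4-(benzyloxy)-3-methoxyphenyl](hydroxy)methyl}dihydrofuran-2(3H)-one | COc1cc(C[C@H]2C(=O)OC[C@@H]2[C@H](O)c2ccc(OCc3ccccc3)c(OC)c2)ccc1OCc1ccccc1 | intermediate
15 | (3R,4R)-4-[(S)-hydroxy(4-hydroxy-3-methoxyphenyl)methyl]-3-(4-hydroxy-3-methoxybenzyl)dihydrofuran-2(3H)-one | COc1cc(C[C@H]2C(=O)OC[C@@H]2[C@H](O)c2ccc(O)c(OC)c2)ccc1O | target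

**Step count**

Total steps: 8. Longest linear sequence: 8 (aldehyde 1 enters in steps 1 and 4).

**Steps most likely to fail**

Step 4 (key aldol). The resident stereocenter beside the enolate carbon may oppose the auxiliary and erode facial selectivity. The electron-rich benzylic aldolate may revert by retro-aldol cleavage on work-up, or may close onto the methyl ester before it is silylated. The fallback builds the same bond by C-acylation and sets the carbinol by hydride. It sets out from acid 5, which through mixed anhydride 7 is joined to (R)-4-benzyl-2-oxazolidinone (PivCl, Et3N, LiCl, THF) to give methyl (2R)-2-[4-(benzyloxy)-3-methoxybenzyl]-4-[(4R)-4-benzyl-2-oxo-1,3-oxazolidin-3-yl]-4-oxobutanoate F1. The R auxiliary is needed because the chelated sodium enolate reacts with the facial sense opposite to that of the boron aldol. NaHMDS in THF at −78 °C and then 4-(benzyloxy)-3-methoxybenzoyl chloride should give the β-keto imide methyl (2R,3S)-3-[4-(benzyloxy)-3-methoxybenzoyl]-2-[4-(benzyloxy)-3-methoxybenzyl]-4-[(4R)-4-benzyl-2-oxo-1,3-oxazolidin-3-yl]-4-oxobutanoate F2, acylated on the enolate face away from the auxiliary benzyl group. Chelation-controlled reduction with Zn(BH4)2 in CH2Cl2/Et2O at −20 °C should give the syn β-hydroxy imide F3, which is adduct 10 with the R auxiliary. TBSOTf and 2,6-lutidine give its silyl ether F4, and NaBH4 in THF/H2O followed by catalytic DBU removes the auxiliary through hydroxy ester 12, so the fallback comes back to the route at compound 13.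

Step 6 (reductive auxiliary removal and lactonisation). The hydride may over-reduce the methyl ester or the newly formed lactone, may open the oxazolidinone ring of the hindered imide instead of the exocyclic carbonyl, or may leave lactonisation incomplete. The fallback separates cleavage from reduction. It sets out from compound 11, whose auxiliary is removed hydrolytically (LiOH, H2O2, THF/H2O, 0 °C) to give (2S,3R)-3-[4-(benzyloxy)-3-methoxybenzyl]-2-{(S)-[4-(benzyloxy)-3-methoxyphenyl][(tert-butyldimethylsilyl)oxy]methyl}-4-methoxy-4-oxobutanoic acid F5. BH3·SMe2 in THF at 0 °C, which reduces a carboxylic acid in the presence of an ester, then gives hydroxy ester 12, and this lactonises (catalytic DBU, toluene), so the fallback comes back at compound 13.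

Step 8 (final hydrogenolysis). Hydrogenolytic loss of the benzylic carbinol C–O bond may compete with O-debenzylation, or traces of acid on the catalyst may ionise the p-hydroxybenzylic alcohol once the phenol is free. The fallback changes the order of unmasking. It sets out from compound 13, which is debenzylated (H2, 10% Pd/C, EtOAc) while the carbinol oxygen still carries the bulky silyl group, giving (3R,4R)-4-{(S)-[(tert-butyldimethylsilyl)oxy](4-hydroxy-3-methoxyphenyl)methyl}-3-(4-hydroxy-3-methoxybenzyl)dihydrofuran-2(3H)-one F6. Desilylation with Et3N·3HF in MeCN at rt, a near-neutral fluoride source that generates no phenoxide, then comes back at compound 15.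

**Further compounds**

F1 | step 4 | methyl (2R)-2-[4-(benzyloxy)-3-methoxybenzyl]-4-[(4R)-4-benzyl-2-oxo-1,3-oxazolidin-3-yl]-4-oxobutanoate | COC(=O)[C@@H](CC(=O)N1[C@H](Cc2ccccc2)COC1=O)Cc1ccc(OCc2ccccc2)c(OC)c1
F2 | step 4 | methyl (2R,3S)-3-[4-(benzyloxy)-3-methoxybenzoyl]-2-[4-(benzyloxy)-3-methoxybenzyl]-4-[(4R)-4-benzyl-2-oxo-1,3-oxazolidin-3-yl]-4-oxobutanoate | COC(=O)[C@H](Cc1ccc(OCc2ccccc2)c(OC)c1)[C@H](C(=O)N1[C@H](Cc2ccccc2)COC1=O)C(=O)c1ccc(OCc2ccccc2)c(OC)c1
F3 | step 4 | methyl (2R,3S)-2-[4-(benzyloxy)-3-methoxybenzyl]-4-[(4R)-4-benzyl-2-oxo-1,3-oxazolidin-3-yl]-3-{(S)-[4-(benzyloxy)-3-methoxyphenyl](hydroxy)methyl}-4-oxobutanoate | COC(=O)[C@H](Cc1ccc(OCc2ccccc2)c(OC)c1)[C@H](C(=O)N1[C@H](Cc2ccccc2)COC1=O)[C@H](O)c1ccc(OCc2ccccc2)c(OC)c1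
F4 | step 4 | tert-butyldimethylsilyl ether of F3 at the carbinol oxygen | COC(=O)[C@H](Cc1ccc(OCc2ccccc2)c(OC)c1)[C@H](C(=O)N1[C@H](Cc2ccccc2)COC1=O)[C@H](O[Si](C)(C)C(C)(C)C)c1ccc(OCc2ccccc2)c(OC)c1
F5 | step 6 | (2S,3R)-3-[4-(benzyloxy)-3-methoxybenzyl]-2-{(S)-[4-(benzyloxy)-3-methoxyphenyl][(tert-butyldimethylsilyl)oxy]methyl}-4-methoxy-4-oxobutanoic acid | COC(=O)[C@H](Cc1ccc(OCc2ccccc2)c(OC)c1)[C@H](C(=O)O)[C@H](O[Si](C)(C)C(C)(C)C)c1ccc(OCc2ccccc2)c(OC)c1
F6 | step 8 | (3R,4R)-4-{(S)-[(tert-butyldimethylsilyl)oxy](4-hydroxy-3-methoxyphenyl)methyl}-3-(4-hydroxy-3-methoxybenzyl)dihydrofuran-2(3H)-one | COc1cc(C[C@H]2C(=O)OC[C@@H]2[C@H](O[Si](C)(C)C(C)(C)C)c2ccc(O)c(OC)c2)ccc1O
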